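Conventions used below: chain atoms are numbered C1 (diarylmethine) to C7 (CH2Ph) in every intermediate. Ar = 4-methoxy-2,6-bis(methoxymethoxy)phenyl (ring A in protected form); MOM = methoxymethyl.
Assumption: the hydrazine reagent 11 (IPNBSH), amide 17 and (−)-Ipc2BCl are taken as purchasable reagents.

## The problem

The target 20 is a cardamonin-type chalcone whose ring A (a 2,4-dihydroxy-6-methoxyphenyl ketone) is alkylated, at the carbon between its two hydroxyls, by C1 of a linear 1,7-diphenylhept-2-en-5-ol chain. No ring has to be built, so the task is to join three arenes to a seven-carbon chain and to control two stereocentres and two E alkenes. C1 (R) is a tertiary C–H carrying ring A, a phenyl group and the E C2=C3 alkene; it has no heteroatom and its two aryl groups differ only in substitution, so it is the hard centre. C5 (S) is an ordinary carbinol, 1,5-related to C1 across the alkene, and cannot control C1 directly; it can, however, set a temporary carbinol at C3 by 1,3-induction, and a C3 stereocentre can hand its chirality to C1 by a 1,3-transposition. Once set, the doubly benzylic and allylic C1–H bond must not meet strong base for long, radicals or hydrogenation catalysts. The 2′-hydroxychalcone is the most fragile unit (flavanone closure in acid or base, conjugate addition, reduction) and belongs at the end, and the phloroglucinol oxygens need masks that leave in mild acid. With the same group on both oxygens flanking C1, the two free positions of ring A are equivalent, so the acyl group can be introduced without a regiochemical question. The enabling feature is that ring A, C1 with its phenyl group, C2 and C3 are the benzo ring, C4, C3 and C2 of a 4-phenylcoumarin: opening the lactone gives the C1=C2 alkene in the ring-fixed Z geometry with C3 at the carbonyl level, and a C3 carbinol on that Z alkene can deliver hydrogen to one face of C1.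

## Retrosynthesis

**20 ⇒ 19 ⇒ 16 + 17.** The last operation only frees the two phenols of bis-MOM chalcone 19. Before that, the aryl–carbonyl bond is cut, so the cinnamoyl unit arrives intact as amide 17 on the aryllithium 18 made from bromide 16. Against this cut stand Friedel–Crafts or Fries acylation (acid on a free phloroglucinol next to an alkene) and building the enone by condensation from an acetophenone (one step more). The precursor 16 lacks the whole enone, and the forward step must acylate without touching C1–H.

**16 ⇒ 15 ⇒ 14.** The C–Br bond and the C5 benzoate are removed in thought. Ring A of 14 is symmetric, so monobromination needs no regiocontrol. The bromine is placed while O5 is still an ester, so that no free hydroxyl can add to a bromonium ion; the ester then has to go because it would not survive an aryllithium.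

**14 ⇒ 10 (+ 11).** The C1–H bond is cut and the alkene moved back from C2=C3 to C1=C2, which reveals the (1Z,3R)-allylic alcohol 10. This trades the heteroatom-free stereocentre C1 for a carbinol at C3 that ordinary carbonyl chemistry can set. The forward reaction (Mitsunobu substitution by 11, diazene formation, sigmatropic loss of N2) must displace at C3 without ionisation and transfer hydrogen through one conformer.

**10 ⇒ 9.** The C3–H bond and the benzoate C–O bond are cut together (Evans–Tishchenko reduction of β-hydroxy enone 9). One operation sets C3 anti to C5 and leaves O3 free and O5 acylated, exactly the differentiation the key step needs. A separate reduction followed by selective protection would cost two further steps.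

**9 ⇒ 6 + 7.** The C4–C5 bond is cut as an aldol addition of methyl ketone 6 to 3-phenylpropanal 7. It is the only C–C bond between the coumarin-derived half and the C5–C7 half, and its formation sets C5. Ketone 6 enolises only at the methyl group. The forward step needs reagent-controlled enantioface selection.

**6 ⇒ 5 ⇒ 2 ⇒ 1.** The methyl–C3 bond is cut back to acid 5. The two aryl MOM ethers and the carboxyl of 5 come from the lactone of 2 by hydroxide opening and capping, which keeps the Z alkene. The 7-O-methyl group comes from selective methylation of commercial 5,7-dihydroxy-4-phenylcoumarin 1. The forward steps must not isomerise the β,β-diaryl alkene.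

## Roads not taken

**Alternative 1:** Ring A is cut at two C–C bonds and grown by heating 3-methoxycyclobutenone A1 with the siloxyalkyne A2, which already carries the whole side chain. Electrocyclic opening to a vinylketene, [2+2] addition to the alkyne, a second opening and a six-electron closure would give the resorcinol mono-silyl ether A3.
- Merits: the annulation is convergent, its regiochemistry is fixed by the polarity of the ynol ether, and it delivers two differentiated ring A oxygens.
- Weak points: the differentiation is of no use here, since both oxygens end as free hydroxyls. C1 must already exist in A2 as a propargylic, allylic and benzylic methine, which has to survive the strongly basic chemistry that makes siloxyalkynes and the heat of the annulation; propargyl–allene isomerisation would erase it. The ketene intermediates also meet an internal alkene.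
- Comparison: the annulation does not solve the C1 problem but moves it to a more labile compound, and A2 would need about as many steps as the whole chosen route. The chosen plan takes ring A ready-made and sets C1 late, with no epimerisable carrier.

**Alternative 2:** The C2=C3 bond is cut. Cross-metathesis of the (R)-3,3-diarylpropene A4 with (S)-1-phenylhex-5-en-3-ol A5 under second-generation Hoveyda–Grubbs catalyst would give A6.
- Merits: this is the most convergent road. A5 is one asymmetric allylation away from 7, and A6 already has the free C5 alcohol. If A4 were at hand in high enantiomeric purity, this road would be shorter than the chosen one.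
- Weak points: A4 is branched at the allylic position with a 2,6-disubstituted aryl group and should react slowly while A5 dimerises. Ruthenium hydrides can move the double bond of A4 or A6 into conjugation with both arenes and destroy C1. The E geometry rests on thermodynamic preference only. The enantioselective construction of the diaryl-allyl centre of A4 is left unsolved.
- Comparison: the chosen plan is longer and linear. Against that it derives C1 by chirality transfer from a carbinol made under substrate control and obtains the E alkene from a conformational lock.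

**Alternative 3:** The C1–phenyl bond is cut. PhMgBr with CuBr·SMe2 would attack C1 of the (E,3R)-allylic picolinate A7 anti to the leaving group and give A8.
- Merits: the stereodefining step forms a C–C bond, the phenyl group enters late (useful for analogues), the E alkene of A7 needs no special source, and picolinate-directed anti-SN2′ substitution has precedent at least equal to that of the diazene route.
- Weak points: the carbon to be attacked carries the 2,6-disubstituted ring A, so a bulky arylcopper must approach the most hindered position. A cinnamyl-type ester with so electron-rich an arene ionises easily. On an E-disubstituted alkene the cis substituent at C1 is only hydrogen, so the two reactive conformers differ little. C3 and C5 must be set and protected differently beforehand, and a silyl ether must be removed afterwards.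
- Comparison: the length is comparable. The chosen plan delivers a hydrogen atom intramolecularly to the crowded carbon, has the stronger conformational bias from the cis aryl group, and obtains its oxygen differentiation in a single reduction.

Key step: step 6

## Route

Step 1
Reactants: 1 5,7-dihydroxy-4-phenylcoumarin
Product: 2 5-hydroxy-7-methoxy-4-phenylcoumarin
Conditions: MeI (1.05 equiv), K2CO3 (1.1 equiv), acetone, 23 °C
Reagents that add atoms: iodomethane, CI
Why: Williamson O-methylation; the 7-OH is the more acidic and accessible phenol (para-conjugated to the lactone carbonyl), whereas the 5-OH is shielded by the peri 4-phenyl group, so one equivalent of MeI should react at O7.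

Step 2
Reactants: 2 5-hydroxy-7-methoxy-4-phenylcoumarin
Product: 5 (Z)-3-Ar-3-phenylprop-2-enoic acid, via tripotassium ring-opened salt 3 (not isolated), via tris-MOM ester 4 (not isolated)
Conditions: KOH (4 equiv), EtOH–H2O, 80 °C; evaporate, PhMe azeotrope; MOMCl (4.5 equiv), DMF, 0 → 23 °C; then LiOH, THF–H2O, 23 °C; 1 M HCl to pH 4, 0 °C
Reagents that add atoms: potassium hydroxide, [K+].[OH-]; chloromethyl methyl ether, COCCl; lithium hydroxide, [Li+].[OH-]
Why: Classical coumarin ring-opening with O-alkylation: hydroxide opens the aryl ester to the Z cinnamate, whose geometry is that of the ring, and MOMCl caps both phenoxides so that relactonisation is no longer possible. The labile methoxymethyl ester formed alongside is saponified in the same flask.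

Step 3
Reactants: 5 (Z)-3-Ar-3-phenylprop-2-enoic acid
Product: 6 (Z)-4-Ar-4-phenylbut-3-en-2-one
Conditions: MeLi (3 equiv), THF, 0 °C; TMSCl, then aq NH4Cl
Reagents that add atoms: methyllithium, [Li]C
Why: Ketone synthesis from a carboxylic acid and an organolithium: MeLi adds to the lithium carboxylate to give a geminal dialkoxide that cannot collapse before the quench, and silylation of excess MeLi before hydrolysis suppresses tertiary alcohol formation. The β-carbon is fully substituted, so conjugate addition is not expected.

Step 4
Reactants: 6 (Z)-4-Ar-4-phenylbut-3-en-2-one; 7 3-phenylpropanal (hydrocinnamaldehyde)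
Product: 9 (1Z,5S)-1-Ar-5-hydroxy-1,7-diphenylhept-1-en-3-one, via Ipc2B dienolate 8 (not isolated)
Conditions: (−)-Ipc2BCl (1.5 equiv), Et3N, Et2O, 0 °C; then 7, −78 → −20 °C; pH 7 buffer, MeOH, H2O2, 0 °C
Reagents that add atoms: none
Why: Boron-mediated aldol addition under reagent control: only the methyl group can enolise (the vinylic side has no γ-hydrogen), and dienolate 8 adds to 7 through a cyclic six-membered transition state. The isopinocampheyl ligands of the (−)-reagent are expected to direct a methyl-ketone enolborinate to the aldehyde Re face, which sets C5 as S; the reagent antipode is the control element and would be switched if the sense were opposite for this dienolate.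

Step 5
Reactants: 9 (1Z,5S)-1-Ar-5-hydroxy-1,7-diphenylhept-1-en-3-one
Product: 10 (1Z,3R,5S)-1-Ar-3-hydroxy-1,7-diphenylhept-1-en-5-yl benzoate
Conditions: SmI2 (0.3 equiv), PhCHO (6 equiv), THF, −10 °C, dark
Reagents that add atoms: benzaldehyde, O=Cc1ccccc1
Why: Evans–Tishchenko reduction: the C5 alkoxide, benzaldehyde and trivalent samarium form a hemiacetal that transfers hydride intramolecularly to the C3 ketone through a chair-like six-membered transition state. This should give the 1,3-anti carbinol (3R) and leave O5 as its benzoate, so C3 is set from C5 and the two oxygens are differentiated in one operation.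

Step 6
Reactants: 10 (1Z,3R,5S)-1-Ar-3-hydroxy-1,7-diphenylhept-1-en-5-yl benzoate; 11 N-isopropylidene-N′-(2-nitrobenzenesulfonyl)hydrazine (IPNBSH)
Product: 14 (1R,2E,5S)-1-Ar-1,7-diphenylhept-2-en-5-yl benzoate, via Mitsunobu hydrazone adduct 12 (not isolated), via allylic diazene 13 (not isolated)
Conditions: 11 (1.5 equiv), PPh3, DEAD, THF, 0 → 23 °C; then CF3CH2OH–H2O (1:1), 23 °C
Reagents that add atoms: none
Why: Mitsunobu activation of the C3 hydroxyl and SN2 displacement by the acidic sulfonamide N–H of 11 invert C3 and give adduct 12 (3S); SN2′ attack is excluded because C1 is fully substituted. Aqueous trifluoroethanol hydrolyses the hydrazone, and loss of 2-nitrobenzenesulfinic acid leaves the monoalkyl diazene 13. Diazene 13 undergoes a concerted retro-ene reaction (sigmatropic loss of N2) that delivers the N–H hydrogen suprafacially to C1 and moves the alkene to C2=C3; this is the known reductive 1,3-transposition of allylic alcohols through monoalkyl diazenes. No ring is closed. The new stereocentre C1 is controlled by the C3 configuration together with the Z geometry: allylic 1,3-strain with the twisted ring A, which is cis to C3, forces C3–H into the alkene plane, so the C3–N bond stands on one face, C4 ends trans across the new alkene (E), and hydrogen reaches C1 on that same face, which gives 1R. The step needs substitution without ionisation and a single reactive conformer; the first is served by the mild Mitsunobu conditions and by the poor cation stabilisation of a ring A twisted out of conjugation, the second by the cis aryl group. The thermally stable adduct from 11 separates substitution from diazene release, so the hindered displacement can be given time. The C5 benzoate is a spectator that keeps O5 out of the Mitsunobu reaction.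

Step 7
Reactants: 14 (1R,2E,5S)-1-Ar-1,7-diphenylhept-2-en-5-yl benzoate
Product: 15 (1R,2E,5S)-1-[3-bromo-4-methoxy-2,6-bis(methoxymethoxy)phenyl]-1,7-diphenylhept-2-en-5-yl benzoate
Conditions: NBS (1.0 equiv), MeCN, −20 → 0 °C, dark
Reagents that add atoms: N-bromosuccinimide, O=C1CCC(=O)N1Br
Why: Electrophilic aromatic bromination: each free position of ring A is ortho to OMe and OMOM and para to the other OMOM, far more nucleophilic than the disubstituted alkene or the phenyl rings. The two positions are equivalent, so one equivalent should give a single monobromide, and the benzoate keeps O5 from bromoetherification.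

Step 8
Reactants: 15 (1R,2E,5S)-1-[3-bromo-4-methoxy-2,6-bis(methoxymethoxy)phenyl]-1,7-diphenylhept-2-en-5-yl benzoate
Product: 16 (1R,2E,5S)-1-[3-bromo-4-methoxy-2,6-bis(methoxymethoxy)phenyl]-1,7-diphenylhept-2-en-5-ol
Conditions: K2CO3 (0.3 equiv), MeOH–THF, 23 °C
Reagents that add atoms: none
Why: Base-catalysed transesterification (methanolysis) of the secondary benzoate; MOM ethers, the aryl bromide and the C1–H bond are inert to carbonate in methanol.

Step 9
Reactants: 16 (1R,2E,5S)-1-[3-bromo-4-methoxy-2,6-bis(methoxymethoxy)phenyl]-1,7-diphenylhept-2-en-5-ol; 17 (E)-N-methoxy-N-methylcinnamamide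
Product: 19 (E)-1-{3-[(1R,2E,5S)-5-hydroxy-1,7-diphenylhept-2-en-1-yl]-6-methoxy-2,4-bis(methoxymethoxy)phenyl}-3-phenylprop-2-en-1-one, via dilithio aryllithium alkoxide 18 (not isolated)
Conditions: n-BuLi (2.2 equiv), THF, −78 °C; then 17 (1.5 equiv), −78 → −20 °C; aq NH4Cl
Reagents that add atoms: none
Why: The first equivalent of n-BuLi forms the C5 alkoxide and the second effects bromine–lithium exchange, which at −78 °C is faster than any deprotonation. Aryllithium 18, flanked by OMe and OMOM, adds 1,2 to amide 17 to give a chelated tetrahedral intermediate that releases the enone only on quench (Weinreb ketone synthesis), so the chalcone never meets the organolithium.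

Step 10
Reactants: 19 (E)-1-{3-[(1R,2E,5S)-5-hydroxy-1,7-diphenylhept-2-en-1-yl]-6-methoxy-2,4-bis(methoxymethoxy)phenyl}-3-phenylprop-2-en-1-one
Product: 20 (E)-1-{2,4-dihydroxy-3-[(1R,2E,5S)-5-hydroxy-1,7-diphenylhept-2-en-1-yl]-6-methoxyphenyl}-3-phenylprop-2-en-1-one
Conditions: 3 M aq HCl, MeOH, 23 → 40 °C
Reagents that add atoms: none
Why: Acid-catalysed acetal exchange of the two aryl MOM ethers with methanol, the usual unmasking of MOM-protected 2′-hydroxychalcones. Dilute acid at mild temperature and the hydrogen-bonded 2′-hydroxyl should keep the enone from closing to the flavanone, and the homoallylic alcohol, the alkene and C1 are not expected to react.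

## Compound list

1 | 5,7-dihydroxy-4-phenylcoumarin | O=c1cc(-c2ccccc2)c2c(O)cc(O)cc2o1 | starting material
2 | 5-hydroxy-7-methoxy-4-phenylcoumarin | COc1cc(O)c2c(-c3ccccc3)cc(=O)oc2c1 | intermediate
3 | tripotassium (Z)-3-(4-methoxy-2,6-dioxidophenyl)-3-phenylprop-2-enoate | COc1cc([O-])c(/C(=C\C(=O)[O-])c2ccccc2)c([O-])c1.[K+].[K+].[K+] | intermediate
4 | methoxymethyl (Z)-3-[4-methoxy-2,6-bis(methoxymethoxy)phenyl]-3-phenylprop-2-enoate | COc1cc(OCOC)c(/C(=C\C(=O)OCOC)c2ccccc2)c(OCOC)c1 | intermediate
5 | (Z)-3-[4-methoxy-2,6-bis(methoxymethoxy)phenyl]-3-phenylprop-2-enoic acid | COc1cc(OCOC)c(/C(=C\C(=O)O)c2ccccc2)c(OCOC)c1 | intermediate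
6 | (Z)-4-[4-methoxy-2,6-bis(methoxymethoxy)phenyl]-4-phenylbut-3-en-2-one | COc1cc(OCOC)c(/C(=C\C(C)=O)c2ccccc2)c(OCOC)c1 | intermediate
7 | 3-phenylpropanal (hydrocinnamaldehyde) | O=CCCc1ccccc1 | starting material
8 | (Z)-[4-Ar-4-phenylbuta-1,3-dien-2-yl]oxy-bis[(−)-isopinocampheyl]borane | COc1cc(OCOC)c(/C(=C\C(=C)OB([C@@H]2C[C@@H]3C[C@@H](C3(C)C)[C@H]2C)[C@@H]2C[C@@H]3C[C@@H](C3(C)C)[C@H]2C)c2ccccc2)c(OCOC)c1 | intermediate
9 | (1Z,5S)-1-Ar-5-hydroxy-1,7-diphenylhept-1-en-3-one | COc1cc(OCOC)c(/C(=C\C(=O)C[C@@H](O)CCc2ccccc2)c2ccccc2)c(OCOC)c1 | intermediate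
10 | (1Z,3R,5S)-1-Ar-3-hydroxy-1,7-diphenylhept-1-en-5-yl benzoate | COc1cc(OCOC)c(/C(=C\[C@H](O)C[C@@H](OC(=O)c2ccccc2)CCc2ccccc2)c2ccccc2)c(OCOC)c1 | intermediate
11 | N-isopropylidene-N′-(2-nitrobenzenesulfonyl)hydrazine (IPNBSH) | CC(C)=NNS(=O)(=O)c1ccccc1[N+](=O)[O-] | starting material
12 | (1Z,3S,5S)-1-Ar-3-[N-(2-nitrophenylsulfonyl)-N′-(propan-2-ylidene)hydrazinyl]-1,7-diphenylhept-1-en-5-yl benzoate | COc1cc(OCOC)c(/C(=C\[C@@H](N(N=C(C)C)S(=O)(=O)c2ccccc2[N+](=O)[O-])C[C@@H](OC(=O)c2ccccc2)CCc2ccccc2)c2ccccc2)c(OCOC)c1 | intermediate
13 | (1Z,3S,5S)-1-Ar-3-diazenyl-1,7-diphenylhept-1-en-5-yl benzoate | COc1cc(OCOC)c(/C(=C\[C@@H](N=N)C[C@@H](OC(=O)c2ccccc2)CCc2ccccc2)c2ccccc2)c(OCOC)c1 | intermediate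
14 | (1R,2E,5S)-1-Ar-1,7-diphenylhept-2-en-5-yl benzoate | COc1cc(OCOC)c([C@H](/C=C/C[C@@H](OC(=O)c2ccccc2)CCc2ccccc2)c2ccccc2)c(OCOC)c1 | intermediate
15 | (1R,2E,5S)-1-[3-bromo-4-methoxy-2,6-bis(methoxymethoxy)phenyl]-1,7-diphenylhept-2-en-5-yl benzoate | COc1cc(OCOC)c([C@H](/C=C/C[C@@H](OC(=O)c2ccccc2)CCc2ccccc2)c2ccccc2)c(OCOC)c1Br | intermediate
16 | (1R,2E,5S)-1-[3-bromo-4-methoxy-2,6-bis(methoxymethoxy)phenyl]-1,7-diphenylhept-2-en-5-ol | COc1cc(OCOC)c([C@H](/C=C/C[C@@H](O)CCc2ccccc2)c2ccccc2)c(OCOC)c1Br | intermediate
17 | (E)-N-methoxy-N-methylcinnamamide | CON(C)C(=O)/C=C/c1ccccc1 | starting material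
18 | lithium (1R,2E,5S)-1-[3-lithio-4-methoxy-2,6-bis(methoxymethoxy)phenyl]-1,7-diphenylhept-2-en-5-olate | COc1cc(OCOC)c([C@H](/C=C/C[C@@H](O[Li])CCc2ccccc2)c2ccccc2)c(OCOC)c1[Li] | intermediate
19 | (E)-1-{3-[(1R,2E,5S)-5-hydroxy-1,7-diphenylhept-2-en-1-yl]-6-methoxy-2,4-bis(methoxymethoxy)phenyl}-3-phenylprop-2-en-1-one | COc1cc(OCOC)c([C@H](/C=C/C[C@@H](O)CCc2ccccc2)c2ccccc2)c(OCOC)c1C(=O)/C=C/c1ccccc1 | intermediate
20 | (E)-1-{2,4-dihydroxy-3-[(1R,2E,5S)-5-hydroxy-1,7-diphenylhept-2-en-1-yl]-6-methoxyphenyl}-3-phenylprop-2-en-1-one | COc1cc(O)c([C@H](/C=C/C[C@@H](O)CCc2ccccc2)c2ccccc2)c(O)c1C(=O)/C=C/c1ccccc1 | target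

## Step count and weak points

Total: 10 steps. Longest linear sequence: 10 steps (1 → 20).

**Step 6 (key step).**
- What may go wrong: the displacement at C3 may not stay SN2. The ortho MOM groups of the twisted ring A flank both faces of C3 and slow the attack of the sulfonamide. The activated allylic oxyphosphonium ion could then ionise towards the diaryl-substituted allyl cation, be intercepted by the neighbouring benzoate, or eliminate to a diene. Each of these erodes the C3 configuration and hence C1.
- A second concern: the alkene geometry passes directly into the C1 configuration, so any E isomer carried into 10 lowers the stereochemical purity of 14.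
- Fallback: from 10, acylation with methyl chloroformate and pyridine gives the allylic methyl carbonate F1. Formate hydrogenolysis under Pd(OAc)2, PBu3, HCO2H and Et3N then forms an allylpalladium intermediate with inversion and delivers hydride from the metal face to the more substituted terminus C1. This is the same stereochemical course as the diazene route and rejoins it at 14.

**Step 4.**
- What may go wrong: enantioface discrimination in methyl-ketone Ipc2BCl aldol additions to unbranched aldehydes is often only moderate. Because C3 and then C1 are derived from C5, any deficit is carried to the end.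
- Fallback: from 6, TMSOTf and Et3N give the 2-silyloxydiene F2. A catalytic enantioselective Mukaiyama aldol addition to 7, under the B-butyl oxazaborolidinone made from N-tosyltryptophan (catalyst antipode chosen for Re-face attack), gives the silyl ether F3. K2CO3 in MeOH removes the silyl group and the route is rejoined at 9.

**Step 2.**
- What may go wrong: the lactone of 2 is deactivated by its 5-phenoxide, so opening may be incomplete. Partial relactonisation may occur before capping. Prolonged heating in base may also let the β,β-diaryl alkene drift from Z towards E through the phenoxide-conjugated form.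
- Fallback: from 2, LiAlH4 reduces the lactone to the Z triol F4, in which no carboxylate and no relactonisation are possible. K2CO3 and MOMCl in acetone cap the two phenols only and give the allylic alcohol F5. MnO2 gives the Z enal F6, MeMgBr gives the carbinol F7, and MnO2 gives 6, where the route is rejoined (steps 2 and 3 are replaced).

**Step 9.**
- What may go wrong: proton transfer from the acidic C1–H to the aryllithium would scramble C1 and the alkene position. Conjugate addition to 17 or slow acylation by the hindered di-ortho-alkoxy aryllithium could also compete.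
- Fallback: from 16, a carbonylative Suzuki–Miyaura coupling with (E)-2-phenylvinylboronic acid (Pd(OAc)2, di(1-adamantyl)-n-butylphosphine, CO, K2CO3) forms the aryl ketone without any organolithium and gives 19 directly. No new compound is made.

**Step 10.**
- What may go wrong: acid may close the freed 2′-hydroxyl onto the enone (flavanone formation) or let a phenol add to the C2=C3 alkene before both MOM groups are gone.
- Fallback: from 16, the aryllithium 18 is acylated with N-methoxy-N-methylacetamide to give the acetophenone F8. The MOM groups are removed with the same acid while no enone is present, giving the dihydroxyacetophenone F9. Claisen–Schmidt condensation with benzaldehyde (KOH, EtOH) then builds the chalcone under base and gives 20.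

## Further compounds

F1 | step 6 | (1Z,3R,5S)-1-Ar-3-(methoxycarbonyloxy)-1,7-diphenylhept-1-en-5-yl benzoate | COc1cc(OCOC)c(/C(=C\[C@H](OC(=O)OC)C[C@@H](OC(=O)c2ccccc2)CCc2ccccc2)c2ccccc2)c(OCOC)c1
F2 | step 4 | (Z)-[4-Ar-4-phenylbuta-1,3-dien-2-yl]oxy-trimethylsilane | COc1cc(OCOC)c(/C(=C\C(=C)O[Si](C)(C)C)c2ccccc2)c(OCOC)c1
F3 | step 4 | (1Z,5S)-1-Ar-1,7-diphenyl-5-(trimethylsilyloxy)hept-1-en-3-one | COc1cc(OCOC)c(/C(=C\C(=O)C[C@@H](O[Si](C)(C)C)CCc2ccccc2)c2ccccc2)c(OCOC)c1
F4 | step 2 | (Z)-2-(3-hydroxy-1-phenylprop-1-en-1-yl)-5-methoxybenzene-1,3-diol | COc1cc(O)c(/C(=C\CO)c2ccccc2)c(O)c1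
F5 | step 2 | (Z)-3-Ar-3-phenylprop-2-en-1-ol | COc1cc(OCOC)c(/C(=C\CO)c2ccccc2)c(OCOC)c1
F6 | step 2 | (Z)-3-Ar-3-phenylprop-2-enal | COc1cc(OCOC)c(/C(=C\C=O)c2ccccc2)c(OCOC)c1
F7 | step 2 | (Z)-4-Ar-4-phenylbut-3-en-2-ol (racemic) | COc1cc(OCOC)c(/C(=C\C(C)O)c2ccccc2)c(OCOC)c1
F0 | step 9 | none | none
F8 | step 10 | 1-{3-[(1R,2E,5S)-5-hydroxy-1,7-diphenylhept-2-en-1-yl]-6-methoxy-2,4-bis(methoxymethoxy)phenyl}ethan-1-one | COc1cc(OCOC)c([C@H](/C=C/C[C@@H](O)CCc2ccccc2)c2ccccc2)c(OCOC)c1C(C)=O
F9 | step 10 | 1-{2,4-dihydroxy-3-[(1R,2E,5S)-5-hydroxy-1,7-diphenylhept-2-en-1-yl]-6-methoxyphenyl}ethan-1-one | COc1cc(O)c([C@H](/C=C/C[C@@H](O)CCc2ccccc2)c2ccccc2)c(O)c1C(C)=O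
A1 | alternative 1 | 3-methoxycyclobut-2-en-1-one | COC1=CC(=O)C1
A2 | alternative 1 | triisopropyl{[(3R,4E,7S)-7-(tert-butyldimethylsilyloxy)-3,9-diphenylnon-4-en-1-yn-1-yl]oxy}silane | CC(C)[Si](C(C)C)(C(C)C)OC#C[C@H](/C=C/C[C@@H](O[Si](C)(C)C(C)(C)C)CCc1ccccc1)c1ccccc1
A3 | alternative 1 | 2-[(1R,2E,5S)-5-(tert-butyldimethylsilyloxy)-1,7-diphenylhept-2-en-1-yl]-5-methoxy-3-(triisopropylsilyloxy)phenol | COc1cc(O)c([C@H](/C=C/C[C@@H](O[Si](C)(C)C(C)(C)C)CCc2ccccc2)c2ccccc2)c(O[Si](C(C)C)(C(C)C)C(C)C)c1
A4 | alternative 2 | 5-methoxy-1,3-bis(methoxymethoxy)-2-[(1R)-1-phenylprop-2-en-1-yl]benzene | COc1cc(OCOC)c([C@H](C=C)c2ccccc2)c(OCOC)c1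
A5 | alternative 2 | (S)-1-phenylhex-5-en-3-ol | C=CC[C@@H](O)CCc1ccccc1
A6 | alternative 2 | (1R,2E,5S)-1-Ar-1,7-diphenylhept-2-en-5-ol | COc1cc(OCOC)c([C@H](/C=C/C[C@@H](O)CCc2ccccc2)c2ccccc2)c(OCOC)c1
A7 | alternative 3 | (1E,3R,5S)-1-Ar-5-(tert-butyldimethylsilyloxy)-7-phenylhept-1-en-3-yl pyridine-2-carboxylate | COc1cc(OCOC)c(/C=C/[C@H](OC(=O)c2ccccn2)C[C@@H](O[Si](C)(C)C(C)(C)C)CCc2ccccc2)c(OCOC)c1
A8 | alternative 3 | tert-butyl{[(1R,2E,5S)-1-Ar-1,7-diphenylhept-2-en-5-yl]oxy}dimethylsilane | COc1cc(OCOC)c([C@H](/C=C/C[C@@H](O[Si](C)(C)C(C)(C)C)CCc2ccccc2)c2ccccc2)c(OCOC)c1
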